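The plan reads the dihydropyranone ring (ring O, C1–C5, with C1 the lactone carbonyl) as three pieces: the C5 carbinol, a terminal C2≡C3 alkyne and one molecule of carbon monoxide. One oxidative carbonylation in methanol places oxygen on C3, forms C1–C2 and closes C1–O5. The complete heterocycle thus grows out of an acyclic chain in a single operation. The precursor, a C2–C20 alkynol, already carries all four stereocentres. The anti C7/C9 diol, tied up as an acetonide, comes from a two-directional catalytic allylation. The syn C5 and C11 carbinols come from a double iodocarbonate cyclisation. Aqueous acid then unmasks the target.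

Key step: step 8

Numbering: every intermediate carries the atom numbers of the target, from C1 (lactone carbonyl) to C20 (chain methyl). O5, O7, O9 and O11 are the oxygens on those carbons.
Assumption: the target is drawn as the enol of a β-keto-δ-lactone, and both tautomers are one compound in equilibrium.
Assumption: the (S)-configured ligand of step 1 is taken to deliver the (S,S)-diol. Comparing the optical rotation with that of the known diol checks this at once, and the antipodal ligand is equally available.

Step 1
Reactants: 1 propane-1,3-diol; 2 allyl acetate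
Product: 3 (4S,6S)-nona-1,8-diene-4,6-diol
Conditions: 2 (10 equiv), [Ir(cod)Cl]2 (5 mol%), (S)-Cl,MeO-BIPHEP (10 mol%), 4-chloro-3-nitrobenzoic acid (20 mol%), Cs2CO3 (40 mol%), 1,4-dioxane, 90 °C
Reagents that add atoms: allyl acetate, C=CCOC(C)=O
Why: Two-directional Krische transfer-hydrogenative allylation: the cyclometallated π-allyliridium C,O-benzoate formed in situ dehydrogenates each primary alcohol and adds allyl to the transient aldehyde through a closed chair transition state whose face is fixed by the ligand, which sets C7 and C9 (anti, C2-symmetric), while the second addition diverts the minor enantiomer of the first into the separable meso diastereomer, so that 3 should be close to enantiopure.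

Step 2
Reactants: 3 (4S,6S)-nona-1,8-diene-4,6-diol
Product: 4 di-tert-butyl (4S,6S)-nona-1,8-diene-4,6-diyl biscarbonate
Conditions: n-BuLi (2.1 equiv), THF, −78 °C; cannulate into Boc2O (4 equiv), THF, −78 → −20 °C
Reagents that add atoms: di-tert-butyl dicarbonate, CC(C)(C)OC(=O)OC(=O)OC(C)(C)C
Why: O-Acylation of a preformed dilithium dialkoxide by inverse addition to excess Boc2O, chosen over DMAP catalysis because 1,3-diols tend to cyclise through the activated mixed anhydride, so that each oxygen is capped before it can attack its neighbour's carbonate; no stereocentre is touched.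

Step 3
Reactants: 4 di-tert-butyl (4S,6S)-nona-1,8-diene-4,6-diyl biscarbonate
Product: 5 bis[(4R,6R)-6-(iodomethyl)-2-oxo-1,3-dioxan-4-yl]methane
Conditions: IBr (2.5 equiv), PhMe, −85 °C; aq Na2S2O3/NaHCO3
Reagents that add atoms: iodine monobromide, BrI
Why: Double Bartlett–Smith iodocarbonate cyclisation: IBr forms the iodonium ion reversibly, the carbonate carbonyl oxygen opens it 6-exo through a chair with both ring substituents equatorial, and loss of the tert-butyl group makes the capture irreversible, which sets C5 syn to C7 and C11 syn to C9 under substrate control.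

Step 4
Reactants: 5 bis[(4R,6R)-6-(iodomethyl)-2-oxo-1,3-dioxan-4-yl]methane
Product: 6 (2R,4R)-1,5-bis[(2R)-oxiran-2-yl]pentane-2,4-diol
Conditions: K2CO3 (6 equiv), MeOH, 0 °C → rt
Reagents that add atoms: none
Why: Carbonate methanolysis followed by intramolecular Williamson displacement (3-exo-tet): the C5 and C11 alkoxides expel the neighbouring primary iodide, and since no carbon–oxygen bond at a stereocentre is broken, all four configurations are retained.

Step 5
Reactants: 6 (2R,4R)-1,5-bis[(2R)-oxiran-2-yl]pentane-2,4-diol
Product: 7 (4R,6R)-2,2-dimethyl-4,6-bis{[(2R)-oxiran-2-yl]methyl}-1,3-dioxane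
Conditions: 2,2-dimethoxypropane (5 equiv), PPTS (5 mol%), CH2Cl2, 0 °C → rt; Et3N quench
Reagents that add atoms: 2,2-dimethoxypropane, COC(C)(C)OC
Why: Acid-catalysed transketalisation with a weak acid that terminal epoxides tolerate; a ketal is preferred to silyl ethers because it cannot migrate to the alkoxides generated at O11 and O5 in steps 6 and 7, and the anti diol gives a twist-boat dioxane that should leave easily in step 9.

Step 6
Reactants: 7 (4R,6R)-2,2-dimethyl-4,6-bis{[(2R)-oxiran-2-yl]methyl}-1,3-dioxane; 8 octylmagnesium bromide
Product: 9 (2S)-1-[(4S,6R)-2,2-dimethyl-6-{[(2R)-oxiran-2-yl]methyl}-1,3-dioxan-4-yl]undecan-2-ol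
Conditions: 8 (0.5 equiv, added over 2 h), CuI (5 mol%), THF, −30 °C; recovered 7 recycled
Reagents that add atoms: octylmagnesium bromide, CCCCCCCC[Mg]Br
Why: Copper-catalysed Grignard opening of a terminal epoxide (SN2 at the unsubstituted carbon C12, C11 untouched): the two oxiranes of C2-symmetric 7 are homotopic, so a single opening at either end gives the same compound 9, and keeping 8 limiting holds double opening to the share that statistics for independent sites predict (about one part in seven of the converted material at this loading), while unreacted 7 is recovered.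

Step 7
Reactants: 9 (2S)-1-[(4S,6R)-2,2-dimethyl-6-{[(2R)-oxiran-2-yl]methyl}-1,3-dioxan-4-yl]undecan-2-ol; 10 lithium acetylide–ethylenediamine complex
Product: 11 (2S)-1-{(4S,6S)-6-[(2S)-2-hydroxypent-4-yn-1-yl]-2,2-dimethyl-1,3-dioxan-4-yl}undecan-2-ol
Conditions: 10 (4 equiv), DMSO, 0 °C → rt
Reagents that add atoms: lithium acetylide (as its ethylenediamine complex), [Li]C#C.NCCN
Why: SN2 alkynylation of the remaining terminal epoxide at C4 in a dipolar aprotic solvent, which delivers the free terminal alkyne directly with no silyl group to remove, one extra equivalent being consumed by the O11 proton; C5 keeps its configuration (the descriptor changes only through priorities) and the ketal is inert to base.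

Step 8
Reactants: 11 (2S)-1-{(4S,6S)-6-[(2S)-2-hydroxypent-4-yn-1-yl]-2,2-dimethyl-1,3-dioxan-4-yl}undecan-2-ol; 12 carbon monoxide; 13 methanol
Product: 15 (6R)-6-{[(4R,6S)-6-[(2S)-2-hydroxyundecyl]-2,2-dimethyl-1,3-dioxan-4-yl]methyl}-4-methoxy-5,6-dihydro-2H-pyran-2-one, via hydroxy methoxyacrylate ester 14 (not isolated)
Conditions: Pd(OCOCF3)2 (5 mol%), 2,2'-isopropylidenebis[(4S)-4-phenyl-2-oxazoline] (7.5 mol%), p-benzoquinone (1.5 equiv), CO (1 atm), MeOH, −20 → 0 °C; cold NaHCO3 quench
Reagents that add atoms: carbon monoxide, [C-]#[O+]; methanol, CO
Why: The bis(oxazoline) complex of divalent palladium binds the terminal C2≡C3 alkyne, methanol attacks the internal carbon C3 from the side away from the metal (Markovnikov anti-oxypalladation), and the C2 vinylpalladium so formed inserts CO to give an acylpalladium that sits cis to the C4 methylene. That acyl group is taken either by O5 directly or by the solvent to give the (E)-ester 14, whose ester carbon is equally cis to C4 and is attacked by O5 in the same flask, so both channels close the ring O5–C1–C2–C3–C4–C5 by 6-exo-trig acyl substitution, after which p-benzoquinone returns zerovalent palladium to the divalent state. The closest known reaction type is the palladium bis(oxazoline)-catalysed oxidative methoxycarbonylation of terminal alkynes to (E)-β-methoxyacrylates, which is established for free homopropargylic alcohols as a route to 4-methoxy-5,6-dihydropyran-2-ones. No stereocentre is formed, and C5, C7, C9 and C11 lie outside the reacting array. The step needs methanol to win over three internal oxygens: 5-endo-dig attack of O5 at C2 is disfavoured by the Markovnikov bias of the terminal alkyne, by the strongly electrophilic ligand-bound metal and by methanol being the solvent, 6-exo-dig attack of O7 at C3 is excluded because O7 is locked in the ketal, and O11 is too remote to reach the alkyne. O5 is deliberately left free, since it is the nucleophile that closes the ring.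

Step 9
Reactants: 15 (6R)-6-{[(4R,6S)-6-[(2S)-2-hydroxyundecyl]-2,2-dimethyl-1,3-dioxan-4-yl]methyl}-4-methoxy-5,6-dihydro-2H-pyran-2-one
Product: 17 (6R)-4-hydroxy-6-[(2R,4S,6S)-2,4,6-trihydroxypentadecyl]-5,6-dihydro-2H-pyran-2-one, via triol enol ether 16 (not isolated)
Conditions: 2 M aq HCl–THF (1:2), rt → 40 °C
Reagents that add atoms: water, O
Why: Specific-acid hydrolysis: the strained ketal falls first to give 16, then protonation of the vinylogous carbonate at C2, addition of water at C3 and loss of methanol give the β-keto lactone, which rests as enol 17, a class of compound that is routinely liberated by acidification with aqueous HCl and should therefore survive the medium; no stereocentre is involved.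

Compound list
1 | propane-1,3-diol | OCCCO | starting material
2 | allyl acetate | C=CCOC(C)=O | starting material
3 | (4S,6S)-nona-1,8-diene-4,6-diol | C=CC[C@H](O)C[C@@H](O)CC=C | intermediate
4 | di-tert-butyl (4S,6S)-nona-1,8-diene-4,6-diyl biscarbonate | C=CC[C@H](OC(=O)OC(C)(C)C)C[C@@H](OC(=O)OC(C)(C)C)CC=C | intermediate
5 | bis[(4R,6R)-6-(iodomethyl)-2-oxo-1,3-dioxan-4-yl]methane (both rings cis-4,6) | IC[C@H]1C[C@@H](C[C@@H]2C[C@H](CI)OC(=O)O2)OC(=O)O1 | intermediate
6 | (2R,4R)-1,5-bis[(2R)-oxiran-2-yl]pentane-2,4-diol | C1O[C@@H]1C[C@H](O)C[C@@H](O)C[C@@H]1CO1 | intermediate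
7 | (4R,6R)-2,2-dimethyl-4,6-bis{[(2R)-oxiran-2-yl]methyl}-1,3-dioxane | C1O[C@@H]1C[C@H]2C[C@H](C[C@@H]3CO3)OC(C)(C)O2 | intermediate
8 | octylmagnesium bromide | CCCCCCCC[Mg]Br | starting material
9 | (2S)-1-[(4S,6R)-2,2-dimethyl-6-{[(2R)-oxiran-2-yl]methyl}-1,3-dioxan-4-yl]undecan-2-ol | CCCCCCCCC[C@H](O)C[C@H]1C[C@H](C[C@@H]2CO2)OC(C)(C)O1 | intermediate
10 | lithium acetylide–ethylenediamine complex | [Li]C#C.NCCN | starting material
11 | (2S)-1-{(4S,6S)-6-[(2S)-2-hydroxypent-4-yn-1-yl]-2,2-dimethyl-1,3-dioxan-4-yl}undecan-2-ol (C2–C20 alkynol, C7/C9 acetonide) | CCCCCCCCC[C@H](O)C[C@H]1C[C@H](C[C@@H](O)CC#C)OC(C)(C)O1 | intermediate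
12 | carbon monoxide | [C-]#[O+] | starting material
13 | methanol | CO | starting material
14 | methyl (2E,5R)-5-hydroxy-6-{(4S,6S)-6-[(2S)-2-hydroxyundecyl]-2,2-dimethyl-1,3-dioxan-4-yl}-3-methoxyhex-2-enoate | CCCCCCCCC[C@H](O)C[C@H]1C[C@H](C[C@@H](O)C/C(OC)=C\C(=O)OC)OC(C)(C)O1 | intermediate
15 | (6R)-6-{[(4R,6S)-6-[(2S)-2-hydroxyundecyl]-2,2-dimethyl-1,3-dioxan-4-yl]methyl}-4-methoxy-5,6-dihydro-2H-pyran-2-one | CCCCCCCCC[C@H](O)C[C@H]1C[C@H](C[C@@H]2CC(OC)=CC(=O)O2)OC(C)(C)O1 | intermediate
16 | (6R)-4-methoxy-6-[(2R,4S,6S)-2,4,6-trihydroxypentadecyl]-5,6-dihydro-2H-pyran-2-one | CCCCCCCCC[C@H](O)C[C@H](O)C[C@@H](O)C[C@@H]1CC(OC)=CC(=O)O1 | intermediate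
17 | (6R)-4-hydroxy-6-[(2R,4S,6S)-2,4,6-trihydroxypentadecyl]-5,6-dihydro-2H-pyran-2-one (CNP0075663.1) | CCCCCCCCC[C@H](O)C[C@H](O)C[C@@H](O)C[C@@H]1CC(O)=CC(=O)O1 | target

Total step count: 9. Longest linear sequence: 9 steps (1 → 17).

Steps most likely to fail

Step 8.
- **Risk:** chemoselectivity may be lost at the palladium-bound alkyne. O5 may close onto C2 ahead of methanol, or the acetylenic C–H bond may undergo oxidative carbonylation. The trifluoroacetic acid released by the catalyst may also slowly methanolyse the ketal, which would let O7 attack C3. Loss of the ketal after ring closure is harmless, because step 9 removes it anyway.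
- **Fallback:** C1–C3 are brought in as one ready-made piece, so neither palladium nor CO is needed. The fallback sets out from epoxide 9. Lithiated methyl propiolate opens it at C4 under BF3·OEt2 activation (THF, −78 °C, Yamaguchi–Hirao conditions) to give the δ-hydroxy ynoate F1. NaOMe in MeOH then adds methoxide to C3 in conjugate fashion and O5 displaces the ester methoxide, a classical entry to 4-methoxy-5,6-dihydropyran-2-ones. The route is rejoined at 15.

Step 9.
- **Risk:** the vinylogous carbonate may hydrolyse only sluggishly. Forcing the acid invites opening of the lactone with decarboxylation of the resulting β-keto acid, or elimination across C4–C5.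
- **Fallback:** the methyl carbon is attacked instead of C3. The fallback sets out from 15, which is heated with LiI in ethyl acetate. This is an SN2 dealkylation in which the stabilised enolate of the β-keto lactone is the leaving group. Mild acidification gives the 4-hydroxy lactone acetonide F2. Aqueous acetic acid (80%) at room temperature then removes the ketal, and the route ends at 17.

Step 2.
- **Risk:** intramolecular transcarbonation between the two oxygens, that is cyclisation of the neighbouring alkoxide onto the first-formed carbonate with loss of tert-butoxide, may outrun the second acylation.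
- **Fallback:** the carbonate nucleophile is made from CO2, which merges steps 2 and 3. The fallback sets out from 3. Its dilithium dialkoxide (n-BuLi, THF) is saturated with CO2 to give the dilithium biscarbonate F3, a species with no electrophilic carbonyl on which to cyclise. I2 at 0 °C then triggers the same 6-exo iodocyclisation, and the route is rejoined at 5. The price is a lower syn preference, which has to be made good by chromatography or crystallisation of 5.

Step 6 is capped by statistics and not by chemistry. Starting bis-epoxide, mono-adduct and double adduct differ by one hydroxyl group each, and unreacted 7 is returned to the flask, so the step is not ranked among the three.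

Further compounds
F1 | step 8 | methyl (5S)-5-hydroxy-6-{(4S,6S)-6-[(2S)-2-hydroxyundecyl]-2,2-dimethyl-1,3-dioxan-4-yl}hex-2-ynoate | CCCCCCCCC[C@H](O)C[C@H]1C[C@H](C[C@@H](O)CC#CC(=O)OC)OC(C)(C)O1
F2 | step 9 | (6R)-4-hydroxy-6-{[(4R,6S)-6-[(2S)-2-hydroxyundecyl]-2,2-dimethyl-1,3-dioxan-4-yl]methyl}-5,6-dihydro-2H-pyran-2-one | CCCCCCCCC[C@H](O)C[C@H]1C[C@H](C[C@@H]2CC(O)=CC(=O)O2)OC(C)(C)O1
F3 | step 2 | dilithium (4S,6S)-nona-1,8-diene-4,6-diyl biscarbonate | [Li+].[Li+].C=CC[C@H](OC(=O)[O-])C[C@@H](OC(=O)[O-])CC=C
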